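**Atom numbering used throughout (caryophyllane numbering).** C1 and C9 are the ring-fusion carbons. C2–C8 complete the nine-membered ring, with a methyl on C4 and the exocyclic methylene on C8. C10 and C11 complete the cyclobutane, with a methyl on C11. C12 is the hemiperketal carbon, C13=C14 the dioxine olefin, and C15 carries a methyl, the hydroxymethyl carbon C17 and the peroxide oxygen.

## Analysis of the target

The target is a bicyclo[7.2.0]undecane. A cyclobutane (C1, C9, C10, C11) is trans-fused to a nine-membered carbocycle that bears an exocyclic methylene at C8 and a trisubstituted 4,5-epoxide whose ring carbons C3 and C6 are trans. At C11, next to a methyl group, stands a 3,6-dihydro-1,2-dioxin-3-ol (C12, C13=C14, C15, O–O bridge from C15 to C12).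

There are seven stereocentres. C1 (S), C9 (R) and C11 (S) lie on the cyclobutane, with H1 and H9 trans, C12 trans to the C2 branch on C1, and C12 cis across the ring to C8. C4 (S) and C5 (S) of the epoxide stand to the ring fusion as in caryophyllene oxide, here in the mirror-image series. C12 (R) and C15 (R) lie in the dioxine, with the C12 hydroxyl and the C17 hydroxymethyl on the same face.

The sensitive groups are the dialkyl peroxide and its hemiperketal (reductants, phosphines, strong base, transition metals), the medium-ring epoxide that opens transannularly with acid, the strained E ring olefin that precedes it, and the exocyclic olefin.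

The synthesis is hard in three places:
- the nine-membered ring with its trans fusion;
- the quaternary C11, whose methyl and C12 branches are similar in size and must be told apart relative to C1;
- the peroxide, whose C15 centre is remote from every other stereocentre and tolerates little chemistry once in place.

The strategy rests on one feature. C8 (a ketone before methylenation) and the C4=C5 olefin (the epoxide before oxidation) are in a γ,δ-unsaturated ketone relationship through C7 and C6. This is the retron of a Claisen rearrangement, so the nine-membered ring can be grown from a seven-membered oxacycle in which oxygen links C8 and C4, C8 carries an exocyclic methylene (C7) and C4 a vinyl group (C5=C6).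

A seven-membered ring cannot hold C3 in the pseudo-equatorial position of the chair transition state. The ring expansion is therefore expected to turn the C4 centre into a Z olefin, and the E geometry that the trans epoxide needs is introduced afterwards by a stereospecific olefin inversion.

## Retrosynthetic reasoning

**Epoxide (38 ⇒ 37).** The C4–O and C5–O bonds are cut last. The epoxide is the most acid-labile group of the target, and the E ring olefin of 37 is its most nucleophilic and most strained double bond. The forward reaction is a peracid oxidation from the outer face of the ring, which has to leave the exocyclic methylene and the dioxine olefin alone.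

**Hemiperketal (37 ⇒ 36 ⇒ 35).** The C12–O bond is cut because it forms by itself once the hydroperoxide at C15 can reach the C12 ketone. That is possible only in the Z enone 36. The forward step therefore only has to isomerise the E enone 35; ring closure then removes the Z isomer from the equilibrium and sets C12 under thermodynamic control.

**C13=C14 (35 ⇒ 34 ⇒ 32 ⇒ 24 + 30).** The enone is cut at the double bond into methyl ketone 24 and aldehyde 30. C11 is quaternary, so 24 can form only one enolate. C15 is quaternary, so 30 cannot enolise. The disconnection is convergent and keeps the peroxide, protected in 30, away from all earlier chemistry.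

**Peroxide fragment (30 ⇒ 29 ⇒ 28 ⇒ 27 ⇒ 26 ⇒ 25).** The C15–O bond is cut back to the oxirane of 25. The peroxide enters at the tertiary carbon with inversion, and the oxirane methylene becomes C17. The hydroxymethyl carbon of 25 becomes the aldehyde carbon C14, which is why the S enantiomer of 2-methylglycidol is required.

**Olefin geometry and C8 methylene (24 ⇒ 23 ⇒ 19/20 ⇒ 18 ⇒ 17).** The ketal of 23 protects C12 up to this point. The E olefin of 23 is traced back to the Z olefin of 18 through the cis-epoxides 19 and 20, whose C–O bonds are cut with inversion of geometry. Both faces of the Z olefin lead to the same E olefin, so no facial selectivity is needed. The exocyclic methylene of 18 comes from the C8 ketone of 17 by ylide methylenation. This is placed before the inversion because the inversion reagent would attack a ketone.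

**Nine-membered ring (17 ⇒ 16).** The C6–C7 bond is cut. In the forward direction the allyl vinyl ether C7=C8–O–C4–C5=C6 of 16 rearranges and the seven-membered oxacycle becomes the nine-membered ketone. The disconnection removes the medium ring in one step and needs no high dilution. It also uses the cyclobutane only as a spectator.

**Enol ether and lactone (16 ⇒ 15 ⇒ 13).** The exocyclic methylene of 16 is cut back to the lactone carbonyl of 15, which a titanium methylidene reagent converts without acid or base. The C8–O bond of 15 is cut to hydroxy acid 13. The forward lactonisation must acylate a tertiary allylic alcohol and close a seven-membered ring on a trans-1,2-disubstituted cyclobutane.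

**Cyclobutane (13 ⇒ 12 ⇒ 10 ⇒ 9 ⇒ 8 ⇒ 7).** The C11–C12 bond and then the C9–C1 and C9–C11 bonds are cut. Diazo ester 7 closes onto its trisubstituted olefin to give bicyclobutane 8, and an acyl-anion equivalent opens the central bond at C11. The E geometry of the chain fixes C1 relative to C11 (methyl cis to the C2 branch, C12 trans). The catalyst chooses the olefin face, and C9 is set by equilibration of the ester.

**Chain (7 ⇒ 6 ⇒ 4 + 5; 4 ⇒ 3 ⇒ 2 ⇒ 1).** The C9–C10 bond is cut to allylic bromide 4 and methyl acetoacetate 5. Bromide 4 comes from the E-methyl group of silylated (R)-linalool 2 by allylic oxidation. Linalool 1 supplies C1–C6, C10, C11, the C11 methyl and the C4 carbinol centre, which is later converted into olefin geometry.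

## Alternatives that were turned down

**Alternative 1:** The C1–C11 bond of the cyclobutane is disconnected. In the forward direction the free pyrrolidine A1 (nitrogen between C1 and C11) is N-aminated by an iodonitrene, the 1,1-diazene loses N2, and the 1,4-biradical collapses to cyclobutane A2.
- For: a pyrrolidine with three contiguous centres, including the quaternary one, is accessible by azomethine ylide cycloaddition with well-understood control, and the contraction is largely stereoretentive. In direct control of the cyclobutane triad this is as strong as or stronger than the rhodium-catalysed closure chosen here.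
- Against: the radical at C11 is ester-stabilised and long-lived, so β-scission to two olefins and loss of configuration compete. Both C11 substituents of A2 (ester and benzyloxymethyl) need redox adjustment to become the methyl group and the C12 ketone. The nine-membered ring is not addressed at all and would still have to be closed from an open chain.
- Comparison: the chosen strategy offers the medium ring by a thermal ring expansion and has C12 at the ketone oxidation level from the moment the cyclobutane exists. It pays with reliance on a chiral catalyst for the absolute configuration.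

**Alternative 2:** Both C–O bonds of the dioxine are disconnected. In the forward direction hydrogen peroxide adds to the C12 ketone of the Z enone epoxide A3, and the hemiperketal hydroperoxide opens the oxirane 6-exo at C15 with inversion. This gives A4, which is identical with 37 of the chosen route.
- For: the peroxide is introduced with the simplest reagent and without protecting groups, and C15 comes from an oxirane of defined configuration. In step economy of the endgame it is stronger than the chosen route.
- Against: it says nothing about the carbocyclic core. The Z enone must be made and kept, since the E isomer cannot cyclise. Addition of a hydroperoxide to a ketone on a quaternary carbon is unfavourable. The acids or molybdenum catalysts that promote it also epoxidise the strained ring olefin with hydrogen peroxide, and they can ionise the tertiary allylic oxirane, with loss of configuration at C15 or attack at C17.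
- Comparison: the chosen route makes the C15–O bond on a small fragment, where its configuration can be secured before coupling, and reaches the same compound by hemiperketal closure alone. It pays with two protecting groups and a longer fragment synthesis.

**Alternative 3:** The C9–C10 bond is disconnected, so that the cyclobutane is closed last on a preformed E-cyclononenone. The C9 enolate of bis-tosylate A5 displaces one of two diastereotopic tosyloxymethyl groups to give ketone A6.
- For: the medium ring is made on a monocyclic substrate where the E olefin could be set by an established method. On olefin geometry it is stronger than the chosen route, which must invert a Z olefin. The trans ring fusion is the thermodynamic one.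
- Against: the closure must distinguish two diastereotopic groups under the influence of C1 alone on a flexible ring, so C11 is weakly controlled. A ketone enolate that can choose between C-alkylation to a four-membered ring and O-alkylation to a six-membered enol ether prefers the latter. The displacement is at a neopentyl carbon. A6 still carries C12 as a neopentyl tosylate that has to be turned into an acyl group.
- Comparison: the chosen route controls C11 by olefin geometry in a stereospecific addition and introduces C12 together with its oxygen. In exchange it accepts two extra steps for the olefin inversion.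

Key step: step 12

**Remarks on the chemistry.**
- The C12 configuration of the target is taken to be the thermodynamically preferred hemiperketal (hydroxyl anomeric, cyclobutyl and hydroxymethyl groups pseudo-equatorial); it is set by equilibration in step 25.
- Rh2(S-NTTL)4 is taken to select the olefin face that leads to 8; should the sense be opposite on this substrate, the enantiomeric catalyst Rh2(R-NTTL)4 is used.

## Route

Step 1
Reactants: 1 (R)-linalool
Product: 2 (3R)-3,7-dimethyl-3-(triethylsilyloxy)octa-1,6-diene
Conditions: TESOTf, 2,6-lutidine, CH2Cl2, −78 to 0 °C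
Reagents that add atoms: triethylsilyl triflate, CC[Si](CC)(CC)OS(=O)(=O)C(F)(F)F
Why: Silylation of a tertiary alcohol with a silyl triflate; the ether shields the hydroxyl from the carbene, the organometallic reagents and the titanium reagent used later and leaves C4 untouched.

Step 2
Reactants: 2 silyl ether
Product: 3 (2E,6R)-2,6-dimethyl-6-(triethylsilyloxy)octa-2,7-dien-1-ol
Conditions: SeO2 (cat.), tBuOOH, CH2Cl2, 0 °C to rt
Reagents that add atoms: selenium dioxide, O=[Se]=O; tert-butyl hydroperoxide, CC(C)(C)OO
Why: Riley allylic oxidation (ene reaction, then [2,3]-shift) attacks the electron-rich trisubstituted olefin at the methyl group trans to the chain, so the E allylic alcohol should result; the vinyl group is far less reactive.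

Step 3
Reactants: 3 allylic alcohol
Product: 4 (2E,6R)-1-bromo-2,6-dimethyl-6-(triethylsilyloxy)octa-2,7-diene
Conditions: CBr4, PPh3, CH2Cl2, 0 °C
Reagents that add atoms: carbon tetrabromide, BrC(Br)(Br)Br
Why: Appel bromination of the primary allylic alcohol under neutral conditions; substitution at the primary carbon keeps the E geometry and the tertiary silyl ether is inert.

Step 4
Reactants: 4 allylic bromide; 5 methyl acetoacetate
Product: 6 methyl (4E,8R)-2-acetyl-4,8-dimethyl-8-(triethylsilyloxy)deca-4,9-dienoate (C2 epimers)
Conditions: NaH, THF, 0 °C to rt (5 in excess)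
Reagents that add atoms: none
Why: C-alkylation of the sodium enolate of a β-keto ester by a primary allylic bromide (SN2) forms C9–C10; excess 5 suppresses dialkylation and the new centre is lost in the next step.

Step 5
Reactants: 6 β-keto ester
Product: 7 methyl (4E,8R)-2-diazo-4,8-dimethyl-8-(triethylsilyloxy)deca-4,9-dienoate
Conditions: 4-acetamidobenzenesulfonyl azide, DBU, MeCN, 0 °C to rt
Reagents that add atoms: 4-acetamidobenzenesulfonyl azide, CC(=O)Nc1ccc(cc1)S(=O)(=O)N=[N+]=[N-]
Why: Regitz deacylative diazo transfer: N2 is delivered to the tertiary α-carbon and the acetyl group leaves as the N-acyl sulfonamide, which gives the α-alkyl-α-diazo ester.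

Step 6
Reactants: 7 diazo ester
Product: 9 methyl (2S,3S)-3-(1-ethoxyethenyl)-3-methyl-2-[(3R)-3-methyl-3-(triethylsilyloxy)pent-4-en-1-yl]cyclobutane-1-carboxylate (epimers at the ester carbon C9), via bicyclobutane ester 8 (not isolated)
Conditions: Rh2(S-NTTL)4 (dirhodium tetrakis[N-naphthaloyl-(S)-tert-leucinate], 1 mol %), toluene, −78 °C, slow addition; then Li[Cu(C(OEt)=CH2)2] (from ethyl vinyl ether, tBuLi, CuBr·SMe2), THF, −78 to −30 °C; 2,6-di-tert-butyl-4-methylphenol, then aq. NH4Cl
Reagents that add atoms: ethyl vinyl ether (as its lithio cuprate), C=COCC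
Why: Rhodium-carbene cyclopropanation of the tethered olefin of an α-allyl-α-diazo ester forms C9–C1 and C9–C11 and gives the bicyclobutane with the chain exo (from the E olefin), the catalyst choosing the olefin face. Strain-release homoconjugate addition of the acyl-anion equivalent then attacks bridgehead C11 from the rear of the central bond, which places C12 trans and the methyl group cis to the C2 branch. C9 is left as a mixture and is corrected in step 8.

Step 7
Reactants: 9 enol ether ester
Product: 10 methyl (2S,3S)-3-methyl-3-(2-methyl-1,3-dioxolan-2-yl)-2-[(3R)-3-methyl-3-(triethylsilyloxy)pent-4-en-1-yl]cyclobutane-1-carboxylate (C9 epimers)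
Conditions: ethylene glycol, PPTS (cat.), CH2Cl2, 4 Å sieves, rt
Reagents that add atoms: ethylene glycol, OCCO
Why: Acid-catalysed addition of the diol to the enol ether and loss of ethanol give the dioxolane without passing through the free ketone; the tertiary silyl ether and the ester are inert to PPTS.

Step 8
Reactants: 10 dioxolane ester
Product: 12 (1R,2S,3S)-3-methyl-3-(2-methyl-1,3-dioxolan-2-yl)-2-[(3R)-3-methyl-3-(triethylsilyloxy)pent-4-en-1-yl]cyclobutane-1-carboxylic acid, via trans methyl ester 11 (not isolated)
Conditions: NaOMe, MeOH, 60 °C; then H2O, 60 °C; 1 M HCl to pH 4 at 0 °C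
Reagents that add atoms: water, O
Why: Equilibration through the ester enolate places C8 trans to the C2 branch and cis-1,3 to the dioxolanyl group, so that all three large groups are pseudo-equatorial, and saponification follows; C1 and C11 have no acidic hydrogen and cannot epimerise.

Step 9
Reactants: 12 silyl ether acid
Product: 13 (1R,2S,3S)-2-[(3R)-3-hydroxy-3-methylpent-4-en-1-yl]-3-methyl-3-(2-methyl-1,3-dioxolan-2-yl)cyclobutane-1-carboxylic acid
Conditions: TBAF, THF, rt; aq. NH4Cl
Reagents that add atoms: none
Why: Fluoride cleavage of the tertiary triethylsilyl ether; carboxylate, dioxolane and olefins do not react.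

Step 10
Reactants: 13 hydroxy acid
Product: 15 (1R,4R,7S,8S)-4-ethenyl-4,8-dimethyl-8-(2-methyl-1,3-dioxolan-2-yl)-3-oxabicyclo[5.2.0]nonan-2-one (trans-fused lactone), via pyridyl thioester 14 (not isolated)
Conditions: 2,2'-dipyridyl disulfide, PPh3, toluene, rt; then AgOTf, toluene/MeCN, 0.002 M, rt to 50 °C
Reagents that add atoms: none
Why: Corey–Nicolaou lactonisation in its silver-promoted form, the thioester activation that acylates tertiary alcohols; the trans-1,2 arrangement on the cyclobutane keeps carboxyl and chain within reach and high dilution suppresses diolide formation.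

Step 11
Reactants: 15 lactone
Product: 16 (1R,4R,7S,8S)-4-ethenyl-4,8-dimethyl-2-methylidene-8-(2-methyl-1,3-dioxolan-2-yl)-3-oxabicyclo[5.2.0]nonane (cyclobutane-fused 2-methylene-7-methyl-7-vinyloxepane)
Conditions: Cp2TiMe2, toluene, 70 °C, dark; filtration through basic alumina
Reagents that add atoms: dimethyltitanocene, C[Ti](C)(C1C=CC=C1)C1C=CC=C1
Why: Petasis methylenation turns the lactone carbonyl into the exocyclic enol ether regiospecifically without acid or base, so C9 keeps its configuration; the dioxolane hides the only other carbonyl group.

Step 12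
Reactants: 16 2-methylene-7-vinyloxepane
Product: 17 (1S,4Z,9R,11S)-4,11-dimethyl-11-(2-methyl-1,3-dioxolan-2-yl)bicyclo[7.2.0]undec-4-en-8-one
Conditions: xylene (degassed, 0.02 M), Et3N (trace), silanised sealed tube, 150–170 °C
Reagents that add atoms: none
Why: The allyl vinyl ether C7=C8–O–C4–C5=C6 undergoes a concerted, suprafacial [3,3]-sigmatropic (Claisen) rearrangement in which C6–C7 forms while C4–O breaks and the C8 carbonyl and the C4=C5 olefin appear. The closest known reaction type is the Claisen ring expansion of 2-methylene-ω-vinyl oxacycles, obtained by methylenation of vinyl lactones, to cycloalkenones two carbons larger. The nine-membered carbocycle is closed by the C6–C7 bond in a ring-enlargement mode: the oxepane oxygen leaves the ring as the carbonyl oxygen and no small ring is formed. No stereocentre is created; C1, C9 and C11 are spectators and the C4 centre is converted into olefin geometry. In the chair transition state the four-carbon tether C9–C1–C2–C3 can only reach the pseudo-axial position at C4, because the pseudo-equatorial one would need an anti C3–C4–O–C8 arrangement that a seven-membered ring cannot adopt, so the Z olefin is expected; the E olefin would need a boat with an eclipsed C8–C9–C1–C2 unit, which the trans fusion excludes. The trans fusion fixes the sign of the C8–C9–C1–C2 torsion, and a model of the chair indicates that it is the 4R epimer, derived from (R)-linalool, whose vinyl group then lies on the matching face. The step needs the sigmatropic path to win over acid-catalysed isomerisation of the enol ether and ionisation of the tertiary allylic C–O bond, which base-washed glass, a trace of amine and the absence of any acid should secure. Carbonyl formation and relief of the trans four-seven fusion drive the reaction.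

Step 13
Reactants: 17 Z ketone
Product: 18 (1S,4Z,9R,11S)-4,11-dimethyl-8-methylidene-11-(2-methyl-1,3-dioxolan-2-yl)bicyclo[7.2.0]undec-4-ene
Conditions: Ph3PCH3Br, KOtBu, toluene, rt to 60 °C
Reagents that add atoms: methyltriphenylphosphonium bromide, C[P+](c1ccccc1)(c1ccccc1)c1ccccc1.[Br-]
Why: Wittig methylenation of the ring ketone; under these basic conditions C9 can only settle in the trans-fused arrangement, the more stable one for the four-nine ring system, and the dioxolane protects C12.

Step 14
Reactants: 18 Z diene
Product: 19 (4R,5S)-cis-4,5-epoxide of 18 and 20 (4S,5R)-cis-4,5-epoxide of 18, used together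
Conditions: mCPBA (1.05 equiv), NaHCO3, CH2Cl2, −20 to 0 °C
Reagents that add atoms: 3-chloroperbenzoic acid, OOC(=O)c1cccc(Cl)c1
Why: Prilezhaev epoxidation prefers the trisubstituted ring olefin to the 1,1-disubstituted exocyclic one; syn addition to the Z olefin gives cis-epoxides and the face is immaterial because both isomers converge in step 15.

Step 15
Reactants: 19 cis-epoxide; 20 cis-epoxide
Product: 23 (1S,4E,9R,11S)-4,11-dimethyl-8-methylidene-11-(2-methyl-1,3-dioxolan-2-yl)bicyclo[7.2.0]undec-4-ene, via lithium phosphino alkoxide 21 (not isolated), via lithium phosphino alkoxide 22 (not isolated)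
Conditions: Ph2PLi, THF, rt; then MeI, rt
Reagents that add atoms: none
Why: Epoxide deoxygenation with inversion of olefin geometry: the phosphide opens the oxirane at the secondary carbon C5 by SN2 (anti), P-methylation gives the betaine, and Wittig-type syn cycloelimination of methyldiphenylphosphine oxide gives the E olefin from either cis-epoxide. The exocyclic olefin and the dioxolane are inert.

Step 16
Reactants: 23 E diene ketal
Product: 24 1-[(1S,4E,9R,11S)-4,11-dimethyl-8-methylidenebicyclo[7.2.0]undec-4-en-11-yl]ethan-1-one
Conditions: PPTS, acetone/H2O (5:1), 45 °C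
Reagents that add atoms: water, O
Why: Mild acid-catalysed hydrolysis of the dioxolane frees the C12 methyl ketone; PPTS is too weak to start a transannular cyclisation of the diene and no epoxide is present yet.

Step 17
Reactants: 25 (S)-2-methylglycidol
Product: 26 tert-butyl{[(2-methyloxiran-2-yl)methyl]oxy}diphenylsilane (same spatial arrangement as 25)
Conditions: TBDPSCl, imidazole, DMF, rt
Reagents that add atoms: tert-butyl(chloro)diphenylsilane, CC(C)(C)[Si](Cl)(c1ccccc1)c1ccccc1
Why: Silylation of the primary alcohol; the bulky silyl ether withstands the acidic perhydrolysis, does not take part as a neighbouring group, and is later removed by fluoride.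

Step 18
Reactants: 26 silyl glycidyl ether
Product: 27 (S)-3-(tert-butyldiphenylsilyloxy)-2-hydroperoxy-2-methylpropan-1-ol
Conditions: H2O2 (anhydrous, in Et2O), H3PMo12O40 (cat.), Et2O, rt
Reagents that add atoms: hydrogen peroxide, OO
Why: Acid-catalysed perhydrolysis of a 2,2-disubstituted oxirane: hydrogen peroxide attacks the tertiary carbon with inversion (borderline SN2), which sets C15; the oxirane oxygen stays on the primary carbon as the future C17 hydroxyl.

Step 19
Reactants: 27 hydroxy hydroperoxide
Product: 28 silyl ether with the hydroperoxide as 2-methoxyprop-2-yl peroxyketal and the alcohol as 2-methoxyprop-2-yl ether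
Conditions: 2-methoxypropene, PPTS (cat.), CH2Cl2, 0 °C
Reagents that add atoms: 2-methoxypropene, COC(C)=C
Why: Acid-catalysed addition of the hydroperoxide and of the alcohol to the enol ether; the peroxyketal and the mixed ketal are stable to base, fluoride and hypervalent iodine and come off together under very mild acid.

Step 20
Reactants: 28 bis-ketal silyl ether
Product: 29 (R)-3-[(2-methoxypropan-2-yl)oxy]-2-[(2-methoxypropan-2-yl)peroxy]-2-methylpropan-1-ol
Conditions: TBAF, THF, 0 °C to rt; aq. NH4Cl
Reagents that add atoms: none
Why: Fluoride desilylation frees the primary alcohol that becomes C14; peroxyketals are inert to fluoride and C15 has no hydrogen for a base-induced peroxide fragmentation.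

Step 21
Reactants: 29 alcohol
Product: 30 (S)-3-[(2-methoxypropan-2-yl)oxy]-2-[(2-methoxypropan-2-yl)peroxy]-2-methylpropanal
Conditions: Dess–Martin periodinane, NaHCO3, CH2Cl2, 0 °C
Reagents that add atoms: none
Why: Buffered Dess–Martin oxidation; the α-carbon is quaternary, so the aldehyde can neither enolise nor epimerise.

Step 22
Reactants: 24 methyl ketone; 30 aldehyde
Product: 32 β-hydroxy ketone (C14 epimers), via lithium enolate 31 (not isolated)
Conditions: LDA, THF, −78 °C; then 30, −78 °C; aq. NH4Cl
Reagents that add atoms: none
Why: Directed aldol addition: the ketone has enolisable hydrogen only on the C13 methyl group and the aldehyde is non-enolisable; the configuration at C14 is irrelevant because it is removed in step 23.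

Step 23
Reactants: 32 aldol adduct
Product: 34 E enone with protected peroxide, via mesylate 33 (not isolated)
Conditions: MsCl, Et3N, CH2Cl2, 0 °C; then DBU, rt
Reagents that add atoms: none
Why: Mesylation and E1cB elimination give the conjugated E enone; the peroxyketal is base-stable and C15 bears no hydrogen, so a Kornblum–DeLaMare fragmentation cannot occur.

Step 24
Reactants: 34 protected E enone
Product: 35 (E)-γ-hydroperoxy enone with free C17 hydroxyl
Conditions: PPTS (cat.), MeOH, 0 °C
Reagents that add atoms: none
Why: Acid-catalysed transketalisation to methanol removes both 2-methoxyprop-2-yl groups; the E enone cannot reach the hydroperoxide, so the open form should be obtained.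

Step 25
Reactants: 35 E hydroperoxy enone
Product: 37 (1S,4E,9R,11S)-11-[(3R,6R)-3-hydroxy-6-(hydroxymethyl)-6-methyl-3,6-dihydro-1,2-dioxin-3-yl]-4,11-dimethyl-8-methylidenebicyclo[7.2.0]undec-4-ene, via Z hydroperoxy enone 36 (not isolated)
Conditions: hν (365 nm), degassed MeCN, 10 °C
Reagents that add atoms: none
Why: Photochemical E/Z isomerisation of the enone; the Z isomer is drained from the photostationary mixture by 6-exo-trig addition of the hydroperoxide to the C12 carbonyl, and the hemiperketal no longer absorbs at 365 nm. C12 equilibrates through the open form to the anomerically stabilised configuration, and the peroxy adduct should be favoured over the isomeric hemiketal from the C17 hydroxyl.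

Step 26
Reactants: 37 dioxinol
Product: 38 target, (1S,4S,5S,9R,11S)-4,5-epoxide of 37
Conditions: mCPBA (1.0 equiv), NaHCO3, CH2Cl2, −20 °C
Reagents that add atoms: 3-chloroperbenzoic acid, OOC(=O)c1cccc(Cl)c1
Why: Prilezhaev epoxidation of the most nucleophilic and most strained olefin, the E trisubstituted ring double bond, from its outer face in the preferred ring conformers, as in the epoxidation of caryophyllene, should give the (4S,5S)-epoxide. The exocyclic methylene and the peroxide-flanked olefin react much more slowly, and bicarbonate protects the epoxide and the hemiperketal from acid.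

## Compound list

1 | (R)-linalool | CC(C)=CCC[C@@](C)(O)C=C | starting material
2 | (3R)-3,7-dimethyl-3-(triethylsilyloxy)octa-1,6-diene | CC(C)=CCC[C@@](C)(O[Si](CC)(CC)CC)C=C | intermediate
3 | (2E,6R)-2,6-dimethyl-6-(triethylsilyloxy)octa-2,7-dien-1-ol | OC/C(C)=C/CC[C@@](C)(O[Si](CC)(CC)CC)C=C | intermediate
4 | (2E,6R)-1-bromo-2,6-dimethyl-6-(triethylsilyloxy)octa-2,7-diene | BrC/C(C)=C/CC[C@@](C)(O[Si](CC)(CC)CC)C=C | intermediate
5 | methyl acetoacetate | CC(=O)CC(=O)OC | starting material
6 | methyl (4E,8R)-2-acetyl-4,8-dimethyl-8-(triethylsilyloxy)deca-4,9-dienoate (C2 epimers) | CC(=O)C(C/C(C)=C/CC[C@@](C)(O[Si](CC)(CC)CC)C=C)C(=O)OC | intermediate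
7 | methyl (4E,8R)-2-diazo-4,8-dimethyl-8-(triethylsilyloxy)deca-4,9-dienoate | COC(=O)C(=[N+]=[N-])C/C(C)=C/CC[C@@](C)(O[Si](CC)(CC)CC)C=C | intermediate
8 | methyl 3-methyl-2-exo-[(3R)-3-methyl-3-(triethylsilyloxy)pent-4-en-1-yl]bicyclo[1.1.0]butane-1-carboxylate | COC(=O)[C@@]12C[C@]1(C)[C@H]2CC[C@@](C)(O[Si](CC)(CC)CC)C=C | intermediate (not isolated)
9 | methyl (2S,3S)-3-(1-ethoxyethenyl)-3-methyl-2-[(3R)-3-methyl-3-(triethylsilyloxy)pent-4-en-1-yl]cyclobutane-1-carboxylate (C1 epimers; ring C1 = C9, ring C2 = C1, ring C3 = C11) | COC(=O)C1C[C@](C)(C(=C)OCC)[C@H]1CC[C@@](C)(O[Si](CC)(CC)CC)C=C | intermediate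
10 | methyl (2S,3S)-3-methyl-3-(2-methyl-1,3-dioxolan-2-yl)-2-[(3R)-3-methyl-3-(triethylsilyloxy)pent-4-en-1-yl]cyclobutane-1-carboxylate (C1 epimers) | COC(=O)C1C[C@](C)(C2(C)OCCO2)[C@H]1CC[C@@](C)(O[Si](CC)(CC)CC)C=C | intermediate
11 | methyl (1R,2S,3S) ester, the trans epimer of 10 | COC(=O)[C@@H]1C[C@](C)(C2(C)OCCO2)[C@H]1CC[C@@](C)(O[Si](CC)(CC)CC)C=C | intermediate (not isolated)
12 | (1R,2S,3S)-3-methyl-3-(2-methyl-1,3-dioxolan-2-yl)-2-[(3R)-3-methyl-3-(triethylsilyloxy)pent-4-en-1-yl]cyclobutane-1-carboxylic acid | OC(=O)[C@@H]1C[C@](C)(C2(C)OCCO2)[C@H]1CC[C@@](C)(O[Si](CC)(CC)CC)C=C | intermediate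
13 | (1R,2S,3S)-2-[(3R)-3-hydroxy-3-methylpent-4-en-1-yl]-3-methyl-3-(2-methyl-1,3-dioxolan-2-yl)cyclobutane-1-carboxylic acid | OC(=O)[C@@H]1C[C@](C)(C2(C)OCCO2)[C@H]1CC[C@@](C)(O)C=C | intermediate
14 | S-(pyridin-2-yl) thioester of 13 | O=C(Sc1ccccn1)[C@@H]1C[C@](C)(C2(C)OCCO2)[C@H]1CC[C@@](C)(O)C=C | intermediate (not isolated)
15 | (1R,4R,7S,8S)-4-ethenyl-4,8-dimethyl-8-(2-methyl-1,3-dioxolan-2-yl)-3-oxabicyclo[5.2.0]nonan-2-one | O=C1O[C@@](C)(C=C)CC[C@H]2[C@H]1C[C@]2(C)C2(C)OCCO2 | intermediate
16 | (1R,4R,7S,8S)-4-ethenyl-4,8-dimethyl-2-methylidene-8-(2-methyl-1,3-dioxolan-2-yl)-3-oxabicyclo[5.2.0]nonane | C=C1O[C@@](C)(C=C)CC[C@H]2[C@H]1C[C@]2(C)C2(C)OCCO2 | intermediate (key-step precursor)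
17 | (1S,4Z,9R,11S)-4,11-dimethyl-11-(2-methyl-1,3-dioxolan-2-yl)bicyclo[7.2.0]undec-4-en-8-one | O=C1CC/C=C(/C)CC[C@H]2[C@H]1C[C@]2(C)C2(C)OCCO2 | intermediate (key-step product)
18 | (1S,4Z,9R,11S)-4,11-dimethyl-8-methylidene-11-(2-methyl-1,3-dioxolan-2-yl)bicyclo[7.2.0]undec-4-ene | C=C1CC/C=C(/C)CC[C@H]2[C@H]1C[C@]2(C)C2(C)OCCO2 | intermediate
19 | (1S,4R,5S,9R,11S)-4,5-epoxide of 18 (cis-epoxide) | C=C1CC[C@@H]2O[C@]2(C)CC[C@H]2[C@H]1C[C@]2(C)C2(C)OCCO2 | intermediate
20 | (1S,4S,5R,9R,11S)-4,5-epoxide of 18 (cis-epoxide, other face) | C=C1CC[C@H]2O[C@@]2(C)CC[C@H]2[C@H]1C[C@]2(C)C2(C)OCCO2 | intermediate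
21 | lithium alkoxide of the 5-(diphenylphosphanyl)-4-ol from 19 (P and O anti) | [Li+].C=C1CC[C@@H](P(c2ccccc2)c2ccccc2)[C@](C)([O-])CC[C@H]2[C@H]1C[C@]2(C)C2(C)OCCO2 | intermediate (not isolated)
22 | lithium alkoxide of the 5-(diphenylphosphanyl)-4-ol from 20 (P and O anti) | [Li+].C=C1CC[C@H](P(c2ccccc2)c2ccccc2)[C@@](C)([O-])CC[C@H]2[C@H]1C[C@]2(C)C2(C)OCCO2 | intermediate (not isolated)
23 | (1S,4E,9R,11S)-4,11-dimethyl-8-methylidene-11-(2-methyl-1,3-dioxolan-2-yl)bicyclo[7.2.0]undec-4-ene | C=C1CC/C=C(\C)CC[C@H]2[C@H]1C[C@]2(C)C2(C)OCCO2 | intermediate
24 | 1-[(1S,4E,9R,11S)-4,11-dimethyl-8-methylidenebicyclo[7.2.0]undec-4-en-11-yl]ethan-1-one | C=C1CC/C=C(\C)CC[C@H]2[C@H]1C[C@]2(C)C(C)=O | intermediate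
25 | (S)-2-methylglycidol | OC[C@@]1(C)CO1 | starting material
26 | tert-butyl{[(2-methyloxiran-2-yl)methyl]oxy}diphenylsilane (spatial arrangement of 25) | CC(C)(C)[Si](OC[C@@]1(C)CO1)(c1ccccc1)c1ccccc1 | intermediate
27 | (S)-3-(tert-butyldiphenylsilyloxy)-2-hydroperoxy-2-methylpropan-1-ol | CC(C)(C)[Si](OC[C@](OO)(C)CO)(c1ccccc1)c1ccccc1 | intermediate
28 | tert-butyldiphenylsilyl ether of 29 | CC(C)(C)[Si](OC[C@](OOC(C)(C)OC)(C)COC(C)(C)OC)(c1ccccc1)c1ccccc1 | intermediate
29 | (R)-3-[(2-methoxypropan-2-yl)oxy]-2-[(2-methoxypropan-2-yl)peroxy]-2-methylpropan-1-ol | OC[C@](OOC(C)(C)OC)(C)COC(C)(C)OC | intermediate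
30 | (S)-3-[(2-methoxypropan-2-yl)oxy]-2-[(2-methoxypropan-2-yl)peroxy]-2-methylpropanal | O=C[C@](OOC(C)(C)OC)(C)COC(C)(C)OC | intermediate
31 | lithium enolate of 24 (C12=C13) | [Li+].C=C1CC/C=C(\C)CC[C@H]2[C@H]1C[C@]2(C)C(=C)[O-] | intermediate (not isolated)
32 | aldol adduct: C12 ketone, C14 hydroxyl (epimers), protected C15 peroxide and C17 ether | C=C1CC/C=C(\C)CC[C@H]2[C@H]1C[C@]2(C)C(=O)CC(O)[C@](OOC(C)(C)OC)(C)COC(C)(C)OC | intermediate
33 | C14 methanesulfonate of 32 | C=C1CC/C=C(\C)CC[C@H]2[C@H]1C[C@]2(C)C(=O)CC(OS(C)(=O)=O)[C@](OOC(C)(C)OC)(C)COC(C)(C)OC | intermediate (not isolated)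
34 | (13E)-enone with protected C15 peroxide and C17 ether | C=C1CC/C=C(\C)CC[C@H]2[C@H]1C[C@]2(C)C(=O)/C=C/[C@](OOC(C)(C)OC)(C)COC(C)(C)OC | intermediate
35 | (13E)-enone with free C15 hydroperoxide and C17 hydroxyl | C=C1CC/C=C(\C)CC[C@H]2[C@H]1C[C@]2(C)C(=O)/C=C/[C@](OO)(C)CO | intermediate
36 | (13Z)-isomer of 35 | C=C1CC/C=C(\C)CC[C@H]2[C@H]1C[C@]2(C)C(=O)/C=C\[C@](OO)(C)CO | intermediate (not isolated)
37 | (1S,4E,9R,11S)-11-[(3R,6R)-3-hydroxy-6-(hydroxymethyl)-6-methyl-3,6-dihydro-1,2-dioxin-3-yl]-4,11-dimethyl-8-methylidenebicyclo[7.2.0]undec-4-ene | C=C1CC/C=C(\C)CC[C@H]2[C@H]1C[C@]2(C)[C@@]1(O)C=C[C@](C)(CO)OO1 | intermediate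
38 | target, (1S,4S,5S,9R,11S)-4,5-epoxide of 37 | C=C1CC[C@@H]2O[C@@]2(C)CC[C@H]2[C@H]1C[C@]2(C)[C@@]1(O)C=C[C@](C)(CO)OO1 | target

## Step count and least certain steps

Total: 26 steps. The longest linear sequence is 21 steps (steps 1–16 and 22–26, from 1). The aldehyde 30 takes 5 steps from 25 (steps 17–21).

**Step 12 (key step).** The trans-fused cyclobutane holds the C8–C9–C1–C2 unit at a wider torsion than the chair transition state prefers. The rearrangement may therefore be slow, and ionisation of the tertiary allylic ether or isomerisation of the exocyclic enol ether into the ring may then compete at the temperature needed.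
Fallback: run the ring expansion in the cis-fused series, whose cyclobutane can pucker to either torsional sense. Setting out from 15, the lactone is epimerised at C9 (LDA at −78 °C and kinetic protonation, or DBU if the cis four-seven fusion is the more stable, as expected) to the cis-fused lactone F1. Petasis methylenation gives the cis-fused enol ether F2, and heating gives the cis-fused Z ketone F3. Base (KOtBu, tBuOH) then epimerises C9 to the more stable trans four-nine fusion, and the route is rejoined at 17.

**Step 6.** Two processes can fail. The carbene of a methyl ester with a trisubstituted olefin may undergo 1,2-hydride shift to the dienoate, or react with eroded face selectivity. The bulky oxygen-substituted cuprate may also transfer poorly to the methyl-bearing bridgehead, so that the bicyclobutane is simply protonated or polymerises.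
Fallback: introduce the acetyl group as a small alkenyl nucleophile and unveil it oxidatively. Setting out from 7, the bicyclobutane 8 is opened with isopropenylmagnesium bromide under CuBr·SMe2/PBu3 catalysis to the isopropenyl cyclobutane ester F4. mCPBA epoxidises the 1,1-disubstituted olefin in preference to the vinyl group to give the epoxide F5, and periodic acid cleaves it to the methyl ketone F6. Ketalisation (ethylene glycol, PPTS, trimethyl orthoformate) rejoins the route at 10.

**Step 10.** Acylation of a hindered tertiary allylic alcohol in a seven-membered ring closure is slow. Intermolecular acylation to diolides and oligomers, or loss of the activated acid by hydrolysis, may win.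
Fallback: avoid the lactone and make the enol ether by alcohol exchange. Setting out from 10, Petasis methylenation of the methyl ester gives the methyl enol ether F7, and TBAF frees the tertiary alcohol to give the hydroxy enol ether F8. Heating F8 with catalytic PPTS in xylene at 140 °C with removal of methanol (Saucy–Marbet conditions) exchanges methanol for the tethered alcohol. The resulting 16 rearranges in the same flask, and the route is rejoined at 17, with C9 equilibrated under the basic conditions of step 13.

**Step 15.** The phosphide may act as a base on the hindered, neopentyl-like oxirane and give allylic alcohols by β-elimination, or the betaine may fail to collapse to the strained E olefin.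
Fallback: reach the E olefin through the trans-epoxide. Setting out from 17, syn-dihydroxylation (OsO4 cat., N-methylmorpholine N-oxide) gives the cis-diols F9 and F10. Mesylation of the secondary hydroxyl and ring closure by the tertiary alkoxide (K2CO3, MeOH) invert C5 and give the trans-epoxy ketones F11 and F12. Wittig methylenation gives the trans-epoxides F13 and F14. Both are deoxygenated with retention by low-valent tungsten (WCl6, n-BuLi, THF), and the route is rejoined at 23; as in the main route, the face of the first oxidation does not matter.

**Step 25.** The excited enone may add intramolecularly to the exocyclic methylene ([2+2]), the O–O bond may be cleaved, or the photostationary state may be unfavourable if hemiperketal closure is slow.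
Fallback: set the Z geometry when the double bond is formed. Setting out from 24, the lithium enolate is C-phosphinylated with bis(2,2,2-trifluoroethyl) phosphorochloridite and oxidised (tBuOOH) to the β-keto phosphonate F15. Still–Gennari olefination with 30 (KHMDS, 18-crown-6, THF, −78 °C) gives the protected Z enone F16. PPTS in methanol removes the ketal groups, and the liberated 36 closes to the hemiperketal; the route is rejoined at 37.

## Further compounds

F1 | step 12 | cis-fused lactone, C9 epimer of 15 | O=C1O[C@@](C)(C=C)CC[C@H]2[C@@H]1C[C@]2(C)C2(C)OCCO2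
F2 | step 12 | cis-fused 2-methylene-7-vinyloxepane, C9 epimer of 16 | C=C1O[C@@](C)(C=C)CC[C@H]2[C@@H]1C[C@]2(C)C2(C)OCCO2
F3 | step 12 | cis-fused Z ketone, C9 epimer of 17 | O=C1CC/C=C(/C)CC[C@H]2[C@@H]1C[C@]2(C)C2(C)OCCO2
F4 | step 6 | methyl (2S,3S)-3-methyl-2-[(3R)-3-methyl-3-(triethylsilyloxy)pent-4-en-1-yl]-3-(prop-1-en-2-yl)cyclobutane-1-carboxylate (C1 epimers) | COC(=O)C1C[C@](C)(C(C)=C)[C@H]1CC[C@@](C)(O[Si](CC)(CC)CC)C=C
F5 | step 6 | 2-methyloxiran-2-yl analogue of F4 (oxirane epimers) | COC(=O)C1C[C@](C)(C2(C)CO2)[C@H]1CC[C@@](C)(O[Si](CC)(CC)CC)C=C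
F6 | step 6 | methyl (2S,3S)-3-acetyl-3-methyl-2-[(3R)-3-methyl-3-(triethylsilyloxy)pent-4-en-1-yl]cyclobutane-1-carboxylate (C1 epimers) | COC(=O)C1C[C@](C)(C(C)=O)[C@H]1CC[C@@](C)(O[Si](CC)(CC)CC)C=C
F7 | step 10 | methyl enol ether from 10 (1-methoxyethenyl in place of the ester, C9 epimers) | COC(=C)C1C[C@](C)(C2(C)OCCO2)[C@H]1CC[C@@](C)(O[Si](CC)(CC)CC)C=C
F8 | step 10 | hydroxy enol ether, desilylated F7 | COC(=C)C1C[C@](C)(C2(C)OCCO2)[C@H]1CC[C@@](C)(O)C=C
F9 | step 15 | (4S,5R)-4,5-dihydroxy ketone from 17 | O=C1CC[C@@H](O)[C@@](C)(O)CC[C@H]2[C@H]1C[C@]2(C)C2(C)OCCO2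
F10 | step 15 | (4R,5S)-4,5-dihydroxy ketone from 17 | O=C1CC[C@H](O)[C@](C)(O)CC[C@H]2[C@H]1C[C@]2(C)C2(C)OCCO2
F11 | step 15 | (4S,5S)-trans-4,5-epoxy ketone | O=C1CC[C@@H]2O[C@@]2(C)CC[C@H]2[C@H]1C[C@]2(C)C2(C)OCCO2
F12 | step 15 | (4R,5R)-trans-4,5-epoxy ketone | O=C1CC[C@H]2O[C@]2(C)CC[C@H]2[C@H]1C[C@]2(C)C2(C)OCCO2
F13 | step 15 | (4S,5S)-trans-4,5-epoxide with C8 methylene | C=C1CC[C@@H]2O[C@@]2(C)CC[C@H]2[C@H]1C[C@]2(C)C2(C)OCCO2
F14 | step 15 | (4R,5R)-trans-4,5-epoxide with C8 methylene | C=C1CC[C@H]2O[C@]2(C)CC[C@H]2[C@H]1C[C@]2(C)C2(C)OCCO2
F15 | step 25 | bis(2,2,2-trifluoroethyl) β-keto phosphonate from 24 | C=C1CC/C=C(\C)CC[C@H]2[C@H]1C[C@]2(C)C(=O)CP(=O)(OCC(F)(F)F)OCC(F)(F)F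
F16 | step 25 | (13Z)-enone with protected C15 peroxide and C17 ether | C=C1CC/C=C(\C)CC[C@H]2[C@H]1C[C@]2(C)C(=O)/C=C\[C@](OOC(C)(C)OC)(C)COC(C)(C)OC
A1 | alternative 1 | 2,2,4,5-tetrasubstituted pyrrolidine (nitrogen between C1 and C11) | COC(=O)[C@]1(COCc2ccccc2)C[C@@H](C(=O)OC(C)(C)C)[C@H](CCC2(C)OCCO2)N1
A2 | alternative 1 | tetrasubstituted cyclobutane | COC(=O)[C@]1(COCc2ccccc2)C[C@@H](C(=O)OC(C)(C)C)[C@@H]1CCC1(C)OCCO1
A3 | alternative 2 | Z enone with 2-methyloxiran-2-yl group at C14 | C=C1CC/C=C(\C)CC[C@H]2[C@H]1C[C@]2(C)C(=O)/C=C\[C@@]1(C)CO1
A4 | alternative 2 | 4,5-deoxy target (identical with 37) | C=C1CC/C=C(\C)CC[C@H]2[C@H]1C[C@]2(C)[C@@]1(O)C=C[C@](C)(CO)OO1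
A5 | alternative 3 | (E)-cyclononenone bis-tosylate | O=C1CC/C=C(\C)CC[C@@H](C1)C(C)(COS(=O)(=O)c1ccc(C)cc1)COS(=O)(=O)c1ccc(C)cc1
A6 | alternative 3 | bicyclo[7.2.0] ketone with C12 tosylate | O=C1CC/C=C(\C)CC[C@H]2[C@H]1C[C@]2(C)COS(=O)(=O)c1ccc(C)cc1
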